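**Plan**
- Ring C is cut at O1–C2 and C3–C4. O1, C8a, C4a and C4 are a latent ortho-quinone methide of ring A, stabilised by the C5 and C7 oxygens; C2–C3 with its phenyl group is styrene.
- The CH2OH of the quinone methide precursor comes from formylation of a symmetric 2-(benzofuran-2-yl)-5-methoxyresorcinol. Chelation to the aldehyde then tells the two hydroxyls apart: one stays free as O1, the other becomes the C7 TIPS ether.
- The benzofuran is cut at its O–C2 bond and at the aryl–CH2 bond, that is, cyclodehydration of a deoxybenzoin made by Pd-catalysed α-arylation of a ring A acetophenone.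
- The aryl bromide comes from 3-methoxy-2-methylphenol: sterically governed C–H borylation/oxidation adds the third oxygen, and MOM-directed lithiation places bromine between OMOM and OMe.
- Forward order: benzofuran ring, then ring A functionalisation, then ring C. The only stereocentre, C2 (S), is set in the cycloaddition by a chiral confined Brønsted acid; both TIPS ethers are removed last.

Key step: step 11

Remark on the chemistry: which antipode of the chiral acid leads to 2S cannot be predicted with confidence; it is assigned in a first screen with both antipodes, and nothing else in the route depends on it. Flavan numbering is used for ring A and ring C.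

**Step 1**
Reactants: 1 3-methoxy-2-methylphenol
Product: 2 triisopropyl(3-methoxy-2-methylphenoxy)silane
Conditions: TIPSCl, imidazole, DMF, rt
Reagents that add atoms: triisopropylsilyl chloride, CC(C)[Si](Cl)(C(C)C)C(C)C
Why: Imidazole-promoted silyl ether formation on a phenol; the bulky, non-coordinating TIPS ether later shields its ortho position from lithiation and should survive the acid, base and hydride steps that follow.

**Step 2**
Reactants: 2 triisopropyl(3-methoxy-2-methylphenoxy)silane
Product: 4 3-methoxy-4-methyl-5-(triisopropylsilyloxy)phenol, via aryl pinacol boronate 3 (not isolated)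
Conditions: [Ir(OMe)(cod)]2 (cat.), 4,4'-di-tert-butyl-2,2'-bipyridine, B2pin2, THF, 80 °C; then Oxone (2KHSO5·KHSO4·K2SO4), acetone/H2O, rt
Reagents that add atoms: bis(pinacolato)diboron, CC1(C)OB(OC1(C)C)B1OC(C)(C)C(C)(C)O1 (boron of 3); potassium peroxymonosulfate, [K+].[O-]S(=O)(=O)OO (oxygen of 4)
Why: Iridium-catalysed aromatic C–H borylation is sterically governed and should go to the only C–H flanked by two hydrogens of this 1,2,3-trisubstituted arene, and the boronate is oxidised to the phenol in the same flask (borylation–oxidation phenol synthesis).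

**Step 3**
Reactants: 4 3-methoxy-4-methyl-5-(triisopropylsilyloxy)phenol
Product: 5 triisopropyl[3-methoxy-5-(methoxymethoxy)-2-methylphenoxy]silane
Conditions: MOMCl, iPr2NEt, CH2Cl2, 0 °C to rt
Reagents that add atoms: chloromethyl methyl ether, COCCl
Why: O-alkylation of the phenol to the MOM acetal installs the directing group for the lithiation.

**Step 4**
Reactants: 5 triisopropyl[3-methoxy-5-(methoxymethoxy)-2-methylphenoxy]silane
Product: 7 [4-bromo-3-methoxy-5-(methoxymethoxy)-2-methylphenoxy]triisopropylsilane, via aryllithium 6 (not isolated)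
Conditions: n-BuLi, TMEDA, THF, 0 °C; then BrCl2CCCl2Br, −78 °C to rt
Reagents that add atoms: n-butyllithium, [Li]CCCC (lithium of 6); 1,2-dibromo-1,1,2,2-tetrachloroethane, BrC(Cl)(Cl)C(Cl)(Cl)Br (bromine of 7)
Why: Directed ortho metalation should take place at the carbon between OMOM and OMe, which is activated by two coordinating oxygens, whereas the position next to the TIPS ether is shielded and not directed; the aryllithium is then brominated by halogen transfer.

**Step 5**
Reactants: 8 1-(2,6-dihydroxy-4-methoxyphenyl)ethanone (2',6'-dihydroxy-4'-methoxyacetophenone)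
Product: 9 1-[4-methoxy-2,6-bis(methoxymethoxy)phenyl]ethanone
Conditions: NaH, MOMCl, DMF, 0 °C to rt
Reagents that add atoms: chloromethyl methyl ether, COCCl
Why: Alkylation of both phenoxides (MOM ether formation), with NaH to overcome chelation of the hydroxyls to the ketone, masks the phenols for the enolate chemistry.

**Step 6**
Reactants: 7 [4-bromo-3-methoxy-5-(methoxymethoxy)-2-methylphenoxy]triisopropylsilane; 9 1-[4-methoxy-2,6-bis(methoxymethoxy)phenyl]ethanone
Product: 10 1-[4-methoxy-2,6-bis(methoxymethoxy)phenyl]-2-[2-methoxy-6-(methoxymethoxy)-3-methyl-4-(triisopropylsilyloxy)phenyl]ethanone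
Conditions: Pd(OAc)2 (5 mol%), XPhos (10 mol%), K3PO4, toluene, 100 °C
Reagents that add atoms: none
Why: Palladium-catalysed α-arylation of a methyl ketone enolate (Buchwald–Hartwig type enolate arylation), in which the bulky biaryl phosphine allows oxidative addition into the hindered electron-rich bromide, the two ortho substituents stop the reaction at monoarylation, and the mild phosphate base spares the aryl silyl ether.

**Step 7**
Reactants: 10 1-[4-methoxy-2,6-bis(methoxymethoxy)phenyl]-2-[2-methoxy-6-(methoxymethoxy)-3-methyl-4-(triisopropylsilyloxy)phenyl]ethanone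
Product: 12 5-methoxy-2-[4-methoxy-5-methyl-6-(triisopropylsilyloxy)-1-benzofuran-2-yl]benzene-1,3-diol, via trihydroxy ketone 11 (not isolated)
Conditions: HCl (2 M in MeOH), THF, 50 °C
Reagents that add atoms: none
Why: Acidic methanolysis removes the three MOM acetals and the freed ortho-hydroxybenzyl ketone cyclodehydrates (hemiketal, then loss of water) to the aromatic benzofuran; only the phenol on the benzyl ring can reach the carbonyl in a five-membered ring, and the aryl TIPS ether should tolerate methanolic HCl.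

**Step 8**
Reactants: 12 5-methoxy-2-[4-methoxy-5-methyl-6-(triisopropylsilyloxy)-1-benzofuran-2-yl]benzene-1,3-diol
Product: 14 2,4-dihydroxy-6-methoxy-3-[4-methoxy-5-methyl-6-(triisopropylsilyloxy)-1-benzofuran-2-yl]benzaldehyde, via aryl iminium chloride 13 (not isolated)
Conditions: POCl3 (1.2 equiv), DMF, MeCN, 0 °C to rt; then aq. NaOAc, 40 °C
Reagents that add atoms: N,N-dimethylformamide, CN(C)C=O; water, O
Why: Vilsmeier–Haack formylation should choose the free resorcinol ring A, which is far more nucleophilic than the ether-substituted benzofuran, and its two open positions are equivalent by symmetry, so no regiochemical question arises.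

**Step 9**
Reactants: 14 2,4-dihydroxy-6-methoxy-3-[4-methoxy-5-methyl-6-(triisopropylsilyloxy)-1-benzofuran-2-yl]benzaldehyde
Product: 15 2-hydroxy-6-methoxy-3-[4-methoxy-5-methyl-6-(triisopropylsilyloxy)-1-benzofuran-2-yl]-4-(triisopropylsilyloxy)benzaldehyde
Conditions: TIPSCl (1.1 equiv), imidazole, DMF, 0 °C to rt
Reagents that add atoms: triisopropylsilyl chloride, CC(C)[Si](Cl)(C(C)C)C(C)C
Why: Chemoselective silylation, because the hydroxyl ortho to the aldehyde is held in a strong intramolecular hydrogen bond and only the more acidic para hydroxyl (the later C7 oxygen) should react.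

**Step 10**
Reactants: 15 2-hydroxy-6-methoxy-3-[4-methoxy-5-methyl-6-(triisopropylsilyloxy)-1-benzofuran-2-yl]-4-(triisopropylsilyloxy)benzaldehyde
Product: 16 2-(hydroxymethyl)-3-methoxy-6-[4-methoxy-5-methyl-6-(triisopropylsilyloxy)-1-benzofuran-2-yl]-5-(triisopropylsilyloxy)phenol
Conditions: NaBH4, THF/MeOH, 0 °C; pH 7 buffer work-up, used without storage
Reagents that add atoms: none
Why: Borohydride 1,2-reduction of the aldehyde to the salicyl alcohol, run cold and worked up neutral so that the electron-rich benzylic alcohol does not ionise prematurely.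

**Step 11**
Reactants: 16 2-(hydroxymethyl)-3-methoxy-6-[4-methoxy-5-methyl-6-(triisopropylsilyloxy)-1-benzofuran-2-yl]-5-(triisopropylsilyloxy)phenol; 17 styrene
Product: 19 (2S)-5-methoxy-8-[4-methoxy-5-methyl-6-(triisopropylsilyloxy)-1-benzofuran-2-yl]-2-phenyl-7-(triisopropylsilyloxy)-3,4-dihydro-2H-chromene, via ortho-quinone methide 18 (not isolated)
Conditions: chiral imidodiphosphorimidate Brønsted acid (BINOL-derived, N-triflyl, 3,3'-aryl groups chosen in a screen, antipode giving 2S; 5 mol%), styrene (5 equiv), 5 Å MS, CHCl3, −40 °C, slow addition of 16; Et3N quench at −40 °C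
Reagents that add atoms: none
Why: Proposed new method: the confined acid protonates the benzylic hydroxyl of 16, water leaves, and the ortho-quinone methide 18, strongly stabilised by the C5 and C7 oxygens, stays hydrogen-bonded (or ion-paired as its O-protonated benzylic cation) to the chiral anion, where the CH2 terminus of styrene attacks the exocyclic carbon (C3–C4) and the ring A oxygen collapses onto the developing benzylic cation (O1–C2) in an asynchronous inverse-electron-demand hetero-Diels–Alder reaction. The closest known reaction types are chiral phosphoric acid catalysed [4+2] cycloadditions of in situ generated aryl-substituted ortho-quinone methides with styrenes and vinyl ethers, confined-acid catalysed [4+2] reactions of plain styrenes with unsubstituted cationic heterodienes, and the thermal racemic quinone methide–styrene route to flavans; new here is enantiocontrol for an unsubstituted methylene quinone methide with unactivated styrene. Ring C closes as a six-membered ring by intermolecular [4+2] cycloaddition, the C–C bond leading and the C–O bond following without a free intermediate. The single new stereocentre C2 is controlled by the catalyst alone, whose pocket differentiates the two faces of the styrene double bond. The step needs 2-phenyl regioselectivity (secured by the polarity match between the nucleophilic CH2 of styrene and the electrophilic methylene), ortho over para quinone methide formation (secured by the TIPS ether on the C7 oxygen) and cross-reaction over self-condensation (secured by excess styrene, slow addition and the substituted, hindered ring A).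

**Step 12**
Reactants: 19 (2S)-5-methoxy-8-[4-methoxy-5-methyl-6-(triisopropylsilyloxy)-1-benzofuran-2-yl]-2-phenyl-7-(triisopropylsilyloxy)-3,4-dihydro-2H-chromene
Product: 20 (2S)-8-(6-hydroxy-4-methoxy-5-methyl-1-benzofuran-2-yl)-5-methoxy-2-phenyl-3,4-dihydro-2H-chromen-7-ol (CNP0000229.1)
Conditions: Bu4NF, AcOH, THF, 0 °C to rt
Reagents that add atoms: none
Why: Fluoride-driven cleavage of both aryl silyl ethers (Si–F bond formation), buffered with acetic acid, should leave the benzylic ether at C2 and its configuration untouched.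

**Compound list**
1 | 3-methoxy-2-methylphenol | COc1cccc(O)c1C | starting material
2 | triisopropyl(3-methoxy-2-methylphenoxy)silane | COc1cccc(O[Si](C(C)C)(C(C)C)C(C)C)c1C | intermediate
3 | 2-[3-methoxy-4-methyl-5-(triisopropylsilyloxy)phenyl]-4,4,5,5-tetramethyl-1,3,2-dioxaborolane | COc1cc(B2OC(C)(C)C(C)(C)O2)cc(O[Si](C(C)C)(C(C)C)C(C)C)c1C | intermediate
4 | 3-methoxy-4-methyl-5-(triisopropylsilyloxy)phenol | COc1cc(O)cc(O[Si](C(C)C)(C(C)C)C(C)C)c1C | intermediate
5 | triisopropyl[3-methoxy-5-(methoxymethoxy)-2-methylphenoxy]silane | COCOc1cc(OC)c(C)c(O[Si](C(C)C)(C(C)C)C(C)C)c1 | intermediate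
6 | [2-methoxy-6-(methoxymethoxy)-3-methyl-4-(triisopropylsilyloxy)phenyl]lithium | [Li]c1c(OC)c(C)c(O[Si](C(C)C)(C(C)C)C(C)C)cc1OCOC | intermediate
7 | [4-bromo-3-methoxy-5-(methoxymethoxy)-2-methylphenoxy]triisopropylsilane | COCOc1cc(O[Si](C(C)C)(C(C)C)C(C)C)c(C)c(OC)c1Br | intermediate
8 | 1-(2,6-dihydroxy-4-methoxyphenyl)ethanone | COc1cc(O)c(C(C)=O)c(O)c1 | starting material
9 | 1-[4-methoxy-2,6-bis(methoxymethoxy)phenyl]ethanone | COCOc1cc(OC)cc(OCOC)c1C(C)=O | intermediate
10 | 1-[4-methoxy-2,6-bis(methoxymethoxy)phenyl]-2-[2-methoxy-6-(methoxymethoxy)-3-methyl-4-(triisopropylsilyloxy)phenyl]ethanone | COCOc1cc(OC)cc(OCOC)c1C(=O)Cc1c(OC)c(C)c(O[Si](C(C)C)(C(C)C)C(C)C)cc1OCOC | intermediate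
11 | 1-(2,6-dihydroxy-4-methoxyphenyl)-2-[2-hydroxy-6-methoxy-5-methyl-4-(triisopropylsilyloxy)phenyl]ethanone | COc1cc(O)c(C(=O)Cc2c(O)cc(O[Si](C(C)C)(C(C)C)C(C)C)c(C)c2OC)c(O)c1 | intermediate
12 | 5-methoxy-2-[4-methoxy-5-methyl-6-(triisopropylsilyloxy)-1-benzofuran-2-yl]benzene-1,3-diol | COc1cc(O)c(-c2cc3c(OC)c(C)c(O[Si](C(C)C)(C(C)C)C(C)C)cc3o2)c(O)c1 | intermediate
13 | N-({2,4-dihydroxy-6-methoxy-3-[4-methoxy-5-methyl-6-(triisopropylsilyloxy)-1-benzofuran-2-yl]phenyl}methylidene)-N-methylmethanaminium chloride | C[N+](C)=Cc1c(OC)cc(O)c(-c2cc3c(OC)c(C)c(O[Si](C(C)C)(C(C)C)C(C)C)cc3o2)c1O.[Cl-] | intermediate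
14 | 2,4-dihydroxy-6-methoxy-3-[4-methoxy-5-methyl-6-(triisopropylsilyloxy)-1-benzofuran-2-yl]benzaldehyde | COc1cc(O)c(-c2cc3c(OC)c(C)c(O[Si](C(C)C)(C(C)C)C(C)C)cc3o2)c(O)c1C=O | intermediate
15 | 2-hydroxy-6-methoxy-3-[4-methoxy-5-methyl-6-(triisopropylsilyloxy)-1-benzofuran-2-yl]-4-(triisopropylsilyloxy)benzaldehyde | COc1cc(O[Si](C(C)C)(C(C)C)C(C)C)c(-c2cc3c(OC)c(C)c(O[Si](C(C)C)(C(C)C)C(C)C)cc3o2)c(O)c1C=O | intermediate
16 | 2-(hydroxymethyl)-3-methoxy-6-[4-methoxy-5-methyl-6-(triisopropylsilyloxy)-1-benzofuran-2-yl]-5-(triisopropylsilyloxy)phenol | COc1cc(O[Si](C(C)C)(C(C)C)C(C)C)c(-c2cc3c(OC)c(C)c(O[Si](C(C)C)(C(C)C)C(C)C)cc3o2)c(O)c1CO | intermediate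
17 | styrene | C=Cc1ccccc1 | starting material
18 | 5-methoxy-2-[4-methoxy-5-methyl-6-(triisopropylsilyloxy)-1-benzofuran-2-yl]-6-methylidene-3-(triisopropylsilyloxy)cyclohexa-2,4-dien-1-one | C=C1C(=O)C(-c2cc3c(OC)c(C)c(O[Si](C(C)C)(C(C)C)C(C)C)cc3o2)=C(O[Si](C(C)C)(C(C)C)C(C)C)C=C1OC | intermediate
19 | (2S)-5-methoxy-8-[4-methoxy-5-methyl-6-(triisopropylsilyloxy)-1-benzofuran-2-yl]-2-phenyl-7-(triisopropylsilyloxy)-3,4-dihydro-2H-chromene | COc1cc(O[Si](C(C)C)(C(C)C)C(C)C)c(-c2cc3c(OC)c(C)c(O[Si](C(C)C)(C(C)C)C(C)C)cc3o2)c2c1CC[C@@H](c1ccccc1)O2 | intermediate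
20 | (2S)-8-(6-hydroxy-4-methoxy-5-methyl-1-benzofuran-2-yl)-5-methoxy-2-phenyl-3,4-dihydro-2H-chromen-7-ol | COc1cc(O)c(-c2cc3c(OC)c(C)c(O)cc3o2)c2c1CC[C@@H](c1ccccc1)O2 | target

**Step count and risks**
Total: 12 steps. Longest linear sequence: 11 steps (steps 1–4 and 6–12); step 5 is a one-step branch.

Most likely to fail:

1. Step 11 (proposed new method). An uncatalysed or loosely ion-paired background cycloaddition may erode the enantioselectivity, the bulky C8 substituent next to the reacting oxygen may keep the quinone methide out of the chiral pocket, and the quinone methide may oligomerise by Friedel–Crafts attack of a second electron-rich arene. The fallback uses known chemistry, sets out from 15 and returns at 19. Aldehyde 15 is condensed with (benzoylmethylene)triphenylphosphorane (toluene, 80 °C, Wittig olefination) to (E)-3-{2-hydroxy-6-methoxy-3-[4-methoxy-5-methyl-6-(triisopropylsilyloxy)-1-benzofuran-2-yl]-4-(triisopropylsilyloxy)phenyl}-1-phenylprop-2-en-1-one F1. The C=C bond is saturated with H2 and RhCl(PPh3)3 to 3-{2-hydroxy-6-methoxy-3-[4-methoxy-5-methyl-6-(triisopropylsilyloxy)-1-benzofuran-2-yl]-4-(triisopropylsilyloxy)phenyl}-1-phenylpropan-1-one F2. Noyori transfer hydrogenation with RuCl(p-cymene)[(R,R)-TsDPEN] and HCO2H/Et3N should give 2-[(3R)-3-hydroxy-3-phenylpropyl]-3-methoxy-6-[4-methoxy-5-methyl-6-(triisopropylsilyloxy)-1-benzofuran-2-yl]-5-(triisopropylsilyloxy)phenol F3, by analogy with aryl alkyl ketones. Mitsunobu cyclisation (PPh3, DIAD, THF, 0 °C) then closes ring C through O1–C2 with inversion and gives 19 as the 2S isomer.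

2. Step 6. Oxidative addition into the di-ortho-substituted, electron-rich bromide may be slow, so that protodebromination or base-induced loss of the aryl silyl ether takes over. The fallback replaces enolate arylation by Sonogashira coupling with 5-endo-dig cyclisation; it sets out from 5 and 9 and returns at 12. Lithiation of 5 as in step 4 (through 6) and an iodine quench give [4-iodo-3-methoxy-5-(methoxymethoxy)-2-methylphenoxy]triisopropylsilane F4, and brief HCl/MeOH treatment gives 2-iodo-3-methoxy-4-methyl-5-(triisopropylsilyloxy)phenol F5. Ketone 9 is converted with LiN(iPr)2 and ClP(O)(OEt)2 into diethyl 1-[4-methoxy-2,6-bis(methoxymethoxy)phenyl]ethenyl phosphate F6, which on elimination with more LiN(iPr)2 gives 2-ethynyl-5-methoxy-1,3-bis(methoxymethoxy)benzene F7. Coupling of F5 with F7 (PdCl2(PPh3)2, CuI, Et3N, DMF, 60 °C) should pass through 2-{[4-methoxy-2,6-bis(methoxymethoxy)phenyl]ethynyl}-3-methoxy-4-methyl-5-(triisopropylsilyloxy)phenol F8, which cyclises in the same flask to 4-methoxy-2-[4-methoxy-2,6-bis(methoxymethoxy)phenyl]-5-methyl-6-(triisopropylsilyloxy)-1-benzofuran F9. HCl/MeOH then removes the two MOM groups and gives 12.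

3. Step 8. Formylation may also occur at C3 or C7 of the benzofuran or run on to a dialdehyde, and the salicyl alcohol that follows in step 10 is prone to over-reduction and self-condensation. The fallback introduces the carbon at the alcohol oxidation level by boronic acid-templated ortho-hydroxymethylation; it sets out from 12 and returns at 16. Heating 12 with PhB(OH)2, paraformaldehyde and catalytic propionic acid in toluene with removal of water should give 5-methoxy-8-[4-methoxy-5-methyl-6-(triisopropylsilyloxy)-1-benzofuran-2-yl]-2-phenyl-4H-1,3,2-benzodioxaborinin-7-ol F10, in which the ortho hydroxyl and the new CH2O group are tied up as the cyclic boronate. The remaining hydroxyl is silylated (TIPSOTf, 2,6-lutidine, CH2Cl2) to 5-methoxy-8-[4-methoxy-5-methyl-6-(triisopropylsilyloxy)-1-benzofuran-2-yl]-2-phenyl-7-(triisopropylsilyloxy)-4H-1,3,2-benzodioxaborinine F11. Boronate exchange with 2,2-dimethylpropane-1,3-diol then releases 16.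

**Further compounds**
F1 | step 11 | (E)-3-{2-hydroxy-6-methoxy-3-[4-methoxy-5-methyl-6-(triisopropylsilyloxy)-1-benzofuran-2-yl]-4-(triisopropylsilyloxy)phenyl}-1-phenylprop-2-en-1-one | O=C(/C=C/c1c(OC)cc(O[Si](C(C)C)(C(C)C)C(C)C)c(-c2cc3c(OC)c(C)c(O[Si](C(C)C)(C(C)C)C(C)C)cc3o2)c1O)c1ccccc1
F2 | step 11 | 3-{2-hydroxy-6-methoxy-3-[4-methoxy-5-methyl-6-(triisopropylsilyloxy)-1-benzofuran-2-yl]-4-(triisopropylsilyloxy)phenyl}-1-phenylpropan-1-one | O=C(CCc1c(OC)cc(O[Si](C(C)C)(C(C)C)C(C)C)c(-c2cc3c(OC)c(C)c(O[Si](C(C)C)(C(C)C)C(C)C)cc3o2)c1O)c1ccccc1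
F3 | step 11 | 2-[(3R)-3-hydroxy-3-phenylpropyl]-3-methoxy-6-[4-methoxy-5-methyl-6-(triisopropylsilyloxy)-1-benzofuran-2-yl]-5-(triisopropylsilyloxy)phenol | O[C@H](CCc1c(OC)cc(O[Si](C(C)C)(C(C)C)C(C)C)c(-c2cc3c(OC)c(C)c(O[Si](C(C)C)(C(C)C)C(C)C)cc3o2)c1O)c1ccccc1
F4 | step 6 | [4-iodo-3-methoxy-5-(methoxymethoxy)-2-methylphenoxy]triisopropylsilane | COCOc1cc(O[Si](C(C)C)(C(C)C)C(C)C)c(C)c(OC)c1I
F5 | step 6 | 2-iodo-3-methoxy-4-methyl-5-(triisopropylsilyloxy)phenol | COc1c(I)c(O)cc(O[Si](C(C)C)(C(C)C)C(C)C)c1C
F6 | step 6 | diethyl 1-[4-methoxy-2,6-bis(methoxymethoxy)phenyl]ethenyl phosphate | C=C(OP(=O)(OCC)OCC)c1c(OCOC)cc(OC)cc1OCOC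
F7 | step 6 | 2-ethynyl-5-methoxy-1,3-bis(methoxymethoxy)benzene | C#Cc1c(OCOC)cc(OC)cc1OCOC
F8 | step 6 | 2-{[4-methoxy-2,6-bis(methoxymethoxy)phenyl]ethynyl}-3-methoxy-4-methyl-5-(triisopropylsilyloxy)phenol | COCOc1cc(OC)cc(OCOC)c1C#Cc1c(O)cc(O[Si](C(C)C)(C(C)C)C(C)C)c(C)c1OC
F9 | step 6 | 4-methoxy-2-[4-methoxy-2,6-bis(methoxymethoxy)phenyl]-5-methyl-6-(triisopropylsilyloxy)-1-benzofuran | COCOc1cc(OC)cc(OCOC)c1-c1cc2c(OC)c(C)c(O[Si](C(C)C)(C(C)C)C(C)C)cc2o1
F10 | step 8 | 5-methoxy-8-[4-methoxy-5-methyl-6-(triisopropylsilyloxy)-1-benzofuran-2-yl]-2-phenyl-4H-1,3,2-benzodioxaborinin-7-ol | COc1cc(O)c(-c2cc3c(OC)c(C)c(O[Si](C(C)C)(C(C)C)C(C)C)cc3o2)c2OB(c3ccccc3)OCc12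
F11 | step 8 | 5-methoxy-8-[4-methoxy-5-methyl-6-(triisopropylsilyloxy)-1-benzofuran-2-yl]-2-phenyl-7-(triisopropylsilyloxy)-4H-1,3,2-benzodioxaborinine | COc1cc(O[Si](C(C)C)(C(C)C)C(C)C)c(-c2cc3c(OC)c(C)c(O[Si](C(C)C)(C(C)C)C(C)C)cc3o2)c2OB(c3ccccc3)OCc12
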